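**Retrosynthetic overview**
- The target is a 3-hydroxy-1,2-dioxane-3-acetic acid (ring O1–O2–C3–C4–C5–C6). The ester is hydrolysed last, and the only ring to be made is closed late by adding a C6 hydroperoxide to the C3 ketone (O2–C3 bond). The C6–O1 bond comes from cobalt-catalysed peroxidation of a C6=CH2 alkene.
- The C2–C3 bond of the β-keto ester comes from Roskamp homologation of a C3 aldehyde. Its C4 methyl centre is set by Evans alkylation with 2,3-dibromopropene.
- Structural feature used: the methyl-bearing methine C2' is the direct neighbour of C1', the CH2 bonded to ring carbon C6. The C2'–CH3 and C1'–C6 bonds are therefore cut together: enantioselective methylalumination of 10-phenyldec-1-ene gives a 2-methylalkyl metal, which is coupled with a C6 vinyl bromide.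
- Ring order: the 1,2-dioxane is the only ring formed (step 10); the phenyl ring is bought.

Key step: step 5

Assumption: the target is read as 3S,4R,6S in the ring and R at C2' (ring numbering O1, O2, C3 hemiketal carbon, C4, C5, C6; side chain C1' on C6 to C10' bearing phenyl). The 3-hydroxy-1,2-dioxane is taken to be the stable ring tautomer of the γ-hydroperoxy ketone, with C3 under thermodynamic control.

**Route**

Step 1
Reactants: 1 10-bromodec-1-ene; 2 phenylmagnesium bromide
Product: 3 10-phenyldec-1-ene
Conditions: Li2CuCl4 (3 mol %), NMP, THF, 0 °C → rt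
Reagents that add atoms: none
Why: Kochi-type copper-catalysed cross-coupling of an aryl Grignard reagent with a primary alkyl bromide should form the aryl–alkyl bond, the remote terminal alkene being inert to the organocopper intermediate.

Step 2
Reactants: 4 (S)-4-benzyl-3-propionyloxazolidin-2-one; 5 2,3-dibromopropene
Product: 7 (S)-4-benzyl-3-[(R)-4-bromo-2-methylpent-4-enoyl]oxazolidin-2-one, via sodium Z-enolate 6 (not isolated)
Conditions: NaHMDS, THF, −78 °C; then 5, −78 → −40 °C
Reagents that add atoms: none
Why: Evans asymmetric alkylation, in which the chelated Z-enolate 6 should displace the allylic bromide of 5 (the vinylic bromide is inert to substitution) on the face opposite the benzyl group of the auxiliary, setting the new centre as R (future C4).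

Step 3
Reactants: 7 (S)-4-benzyl-3-[(R)-4-bromo-2-methylpent-4-enoyl]oxazolidin-2-one
Product: 8 (R)-4-bromo-2-methylpent-4-en-1-ol
Conditions: LiBH4, MeOH (1 equiv), THF, 0 °C
Reagents that add atoms: none
Why: Reductive cleavage of the N-acyl oxazolidinone with lithium borohydride should give the primary alcohol and release the auxiliary without touching the vinyl bromide or the α-methyl centre.

Step 4
Reactants: 8 (R)-4-bromo-2-methylpent-4-en-1-ol
Product: 9 (R)-[(4-bromo-2-methylpent-4-en-1-yl)oxy](tert-butyl)dimethylsilane
Conditions: TBSCl, imidazole, CH2Cl2, 0 °C → rt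
Reagents that add atoms: tert-butyldimethylsilyl chloride, CC(C)(C)[Si](C)(C)Cl
Why: Imidazole-promoted silylation of a primary alcohol masks the hydroxyl against the organoaluminium and organozinc species of step 5.

Step 5
Reactants: 3 10-phenyldec-1-ene; 10 trimethylaluminium; 9 (R)-[(4-bromo-2-methylpent-4-en-1-yl)oxy](tert-butyl)dimethylsilane
Product: 13 tert-butyl{[(2R,6R)-2,6-dimethyl-4-methylidene-14-phenyltetradecyl]oxy}dimethylsilane, via alkylalane 11 (not isolated), via alkylzinc triflate 12 (not isolated)
Conditions: 3 (1.4 equiv), 10 (2.5 equiv), (−)-bis(1-neomenthylindenyl)zirconium dichloride (5 mol %), CH2Cl2, 0 °C → rt; evaporate volatiles; Zn(OTf)2, DMF, 70 °C; then 9 (1.0 equiv), Pd(PPh3)4 (5 mol %), DMF, rt → 70 °C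
Reagents that add atoms: none
Why: The cationic methylzirconocene generated from the chiral zirconocene dichloride and Me3Al adds Zr–CH3 across the terminal alkene of 3, methyl to the internal carbon (future C2') and metal to the terminal carbon (future C1'), and zirconium-to-aluminium exchange releases alane 11 and regenerates the catalyst. After removal of excess Me3Al, Zn(OTf)2 in DMF converts 11 into the more reactive alkylzinc 12, zerovalent palladium inserts into the C–Br bond of 9, and transmetalation followed by reductive elimination forms the C1'–C6 bond; this is the known Negishi sequence of zirconium-catalysed asymmetric carboalumination followed by zinc-promoted, palladium-catalysed alkyl–alkenyl coupling. No ring closes in this step. The new stereocentre C2' (R) is set by the catalyst alone, the (−)-neomenthylindenyl ligand pair being the one that gives (R)-2-methylalkyl metals from unbranched 1-alkenes, while C4 (R) is carried unchanged in 9 because it is not adjacent to a reacting centre. The step needs enantioface selectivity (usually only moderate to good for methyl transfer, so a minor C2' epimer is expected and would be removed by HPLC at the stage of 19 or avoided by the fallback), delivery of methyl to the internal alkene carbon (secured by the preference of zirconium for the unhindered terminal carbon) and transfer of the 2-methylalkyl group rather than a methyl group to palladium, which the excess of 11 over 9 and the zinc triflate/DMF medium are meant to secure.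

Step 6
Reactants: 13 tert-butyl{[(2R,6R)-2,6-dimethyl-4-methylidene-14-phenyltetradecyl]oxy}dimethylsilane
Product: 14 (2R,6R)-2,6-dimethyl-4-methylidene-14-phenyltetradecan-1-ol
Conditions: TBAF, THF, 0 °C → rt
Reagents that add atoms: none
Why: Fluoride-induced cleavage of the primary TBS ether (driven by Si–F bond formation) should free the alcohol while leaving the 1,1-disubstituted alkene and both stereocentres untouched.

Step 7
Reactants: 14 (2R,6R)-2,6-dimethyl-4-methylidene-14-phenyltetradecan-1-ol
Product: 15 (2R,6R)-2,6-dimethyl-4-methylidene-14-phenyltetradecanal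
Conditions: Dess–Martin periodinane, CH2Cl2, 0 °C → rt; crude aldehyde used at once
Reagents that add atoms: none
Why: Dess–Martin oxidation converts the primary alcohol into the aldehyde under near-neutral conditions, so the α-methyl centre (future C4) should not epimerise.

Step 8
Reactants: 15 (2R,6R)-2,6-dimethyl-4-methylidene-14-phenyltetradecanal
Product: 16 ethyl (4R,8R)-4,8-dimethyl-6-methylidene-3-oxo-16-phenylhexadecanoate
Conditions: ethyl diazoacetate, SnCl2 (10 mol %), CH2Cl2, rt
Reagents that add atoms: ethyl diazoacetate, CCOC(=O)C=[N+]=[N-]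
Why: Roskamp homologation, in which SnCl2 activates the aldehyde, the diazo ester adds and a 1,2-hydride shift with loss of N2 gives the β-keto ester under conditions that α-branched aldehydes tolerate without loss of configuration.

Step 9
Reactants: 16 ethyl (4R,8R)-4,8-dimethyl-6-methylidene-3-oxo-16-phenylhexadecanoate
Product: 17 ethyl (4R,8R)-4,6,8-trimethyl-3-oxo-16-phenyl-6-[(triethylsilyl)peroxy]hexadecanoate (both C6 epimers)
Conditions: Co(acac)2 (10 mol %), O2 (1 atm), Et3SiH, ClCH2CH2Cl, rt
Reagents that add atoms: dioxygen, O=O; triethylsilane, CC[SiH](CC)CC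
Why: Mukaiyama–Isayama hydroperoxysilylation, in which a cobalt hydride transfers hydrogen to the CH2 terminus, the tertiary C6 radical traps O2 and the cobalt peroxide is silylated by Et3SiH, so the peroxide enters at the more substituted carbon; nothing controls the new C6 centre, so both epimers are expected and are separated after ring closure.

Step 10
Reactants: 17 ethyl (4R,8R)-4,6,8-trimethyl-3-oxo-16-phenyl-6-[(triethylsilyl)peroxy]hexadecanoate (both C6 epimers)
Product: 19 ethyl 2-[(3S,4R,6S)-3-hydroxy-4,6-dimethyl-6-[(2R)-2-methyl-10-phenyldecyl]-1,2-dioxan-3-yl]acetate, via hydroperoxy ketone 18 (not isolated)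
Conditions: TBAF, AcOH, THF, 0 °C; then chromatography (HPLC if needed) to remove the C6 epimer
Reagents that add atoms: none
Why: Fluoride cleaves the Si–O bond of the silyl peroxide and the freed C6 hydroperoxide adds 6-exo to the electrophilic C3 ketone (intramolecular peroxy-hemiketalisation) to give the 1,2-dioxan-3-ol, whose C3 should equilibrate to the anomer with axial OH and equatorial CH2CO2Et, which is 3S in the 6S series.

Step 11
Reactants: 19 ethyl 2-[(3S,4R,6S)-3-hydroxy-4,6-dimethyl-6-[(2R)-2-methyl-10-phenyldecyl]-1,2-dioxan-3-yl]acetate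
Product: 20 2-[(3S,4R,6S)-3-hydroxy-4,6-dimethyl-6-[(2R)-2-methyl-10-phenyldecyl]-1,2-dioxan-3-yl]acetic acid
Conditions: LiOH, THF/H2O, 0 °C; then cold dilute HCl to pH 3
Reagents that add atoms: lithium hydroxide, [Li+].[OH-]
Why: Mild saponification of the ethyl ester followed by cold acidification should give the acid, because C6 is quaternary and C3 bears no hydrogen, so base-induced Kornblum–DeLaMare cleavage of the O–O bond cannot occur and the hemiketal re-closes to the same thermodynamic anomer.

**Compound list**
1 | 10-bromodec-1-ene | C=CCCCCCCCCBr | starting material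
2 | phenylmagnesium bromide | Br[Mg]c1ccccc1 | starting material
3 | 10-phenyldec-1-ene | C=CCCCCCCCCc1ccccc1 | intermediate
4 | (S)-4-benzyl-3-propionyloxazolidin-2-one | CCC(=O)N1[C@@H](Cc2ccccc2)COC1=O | starting material
5 | 2,3-dibromopropene | C=C(Br)CBr | starting material
6 | sodium Z-enolate of 4 | C/C=C(\[O-])N1[C@@H](Cc2ccccc2)COC1=O.[Na+] | intermediate
7 | (S)-4-benzyl-3-[(R)-4-bromo-2-methylpent-4-enoyl]oxazolidin-2-one | C=C(Br)C[C@@H](C)C(=O)N1[C@@H](Cc2ccccc2)COC1=O | intermediate
8 | (R)-4-bromo-2-methylpent-4-en-1-ol | C=C(Br)C[C@@H](C)CO | intermediate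
9 | (R)-[(4-bromo-2-methylpent-4-en-1-yl)oxy](tert-butyl)dimethylsilane | C=C(Br)C[C@@H](C)CO[Si](C)(C)C(C)(C)C | intermediate
10 | trimethylaluminium | C[Al](C)C | starting material
11 | (R)-dimethyl(2-methyl-10-phenyldecyl)alumane | C[C@H](CCCCCCCCc1ccccc1)C[Al](C)C | intermediate
12 | (R)-(2-methyl-10-phenyldecyl)zinc trifluoromethanesulfonate | C[C@H](CCCCCCCCc1ccccc1)C[Zn]OS(=O)(=O)C(F)(F)F | intermediate
13 | tert-butyl{[(2R,6R)-2,6-dimethyl-4-methylidene-14-phenyltetradecyl]oxy}dimethylsilane | C[C@H](CCCCCCCCc1ccccc1)CC(=C)C[C@@H](C)CO[Si](C)(C)C(C)(C)C | intermediate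
14 | (2R,6R)-2,6-dimethyl-4-methylidene-14-phenyltetradecan-1-ol | C[C@H](CCCCCCCCc1ccccc1)CC(=C)C[C@@H](C)CO | intermediate
15 | (2R,6R)-2,6-dimethyl-4-methylidene-14-phenyltetradecanal | C[C@H](CCCCCCCCc1ccccc1)CC(=C)C[C@@H](C)C=O | intermediate
16 | ethyl (4R,8R)-4,8-dimethyl-6-methylidene-3-oxo-16-phenylhexadecanoate | C[C@H](CCCCCCCCc1ccccc1)CC(=C)C[C@@H](C)C(=O)CC(=O)OCC | intermediate
17 | ethyl (4R,8R)-4,6,8-trimethyl-3-oxo-16-phenyl-6-[(triethylsilyl)peroxy]hexadecanoate (both C6 epimers) | C[C@H](CCCCCCCCc1ccccc1)CC(C)(OO[Si](CC)(CC)CC)C[C@@H](C)C(=O)CC(=O)OCC | intermediate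
18 | ethyl (4R,8R)-6-hydroperoxy-4,6,8-trimethyl-3-oxo-16-phenylhexadecanoate (both C6 epimers) | C[C@H](CCCCCCCCc1ccccc1)CC(C)(OO)C[C@@H](C)C(=O)CC(=O)OCC | intermediate
19 | ethyl 2-[(3S,4R,6S)-3-hydroxy-4,6-dimethyl-6-[(2R)-2-methyl-10-phenyldecyl]-1,2-dioxan-3-yl]acetate | C[C@H](CCCCCCCCc1ccccc1)C[C@@]1(C)C[C@@H](C)[C@](O)(CC(=O)OCC)OO1 | intermediate
20 | 2-[(3S,4R,6S)-3-hydroxy-4,6-dimethyl-6-[(2R)-2-methyl-10-phenyldecyl]-1,2-dioxan-3-yl]acetic acid | C[C@H](CCCCCCCCc1ccccc1)C[C@@]1(C)C[C@@H](C)[C@](O)(CC(=O)O)OO1 | target

**Summary**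
Total step count: 11. Longest linear sequence: 10 steps (steps 2 to 11, from 4 and 5 to 20).

**Steps most likely to fail**

Step 5. What may go wrong: incomplete enantioface discrimination in the methylalumination, and competing transfer of methyl groups from aluminium to palladium in the coupling. The fallback sets out from 3, through alane 11 made as in step 5. The alane is oxidised with O2 to (R)-2-methyl-10-phenyldecan-1-ol F1. Its enantiomeric purity is raised by lipase-catalysed acetylation (Amano lipase PS, vinyl acetate), in which the minor enantiomer is expected to react faster and leave as (S)-2-methyl-10-phenyldecyl acetate F2. F1 is converted with I2, PPh3 and imidazole into [(9R)-10-iodo-9-methyldecyl]benzene F3. Zinc insertion (Zn dust, LiCl, THF) gives (R)-(2-methyl-10-phenyldecyl)zinc iodide F4, and Pd(PPh3)4-catalysed Negishi coupling of F4 with 9 comes back to the route at 13.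

Step 9. What may go wrong: the enolisable β-keto ester may bind the cobalt catalyst or be oxidised at its activated CH2 under O2, lowering conversion to the silyl peroxide; the lack of facial control at C6 remains in any case. The fallback sets out from aldehyde 15. Aldol addition of the lithium enolate of ethyl acetate (LDA, THF, −78 °C) gives ethyl (4R,8R)-3-hydroxy-4,8-dimethyl-6-methylidene-16-phenylhexadecanoate F5 (both C3 epimers, which is of no consequence). Peroxidation of F5 with Co(acac)2, O2 and Et3SiH gives ethyl (4R,8R)-3-hydroxy-4,6,8-trimethyl-16-phenyl-6-[(triethylsilyl)peroxy]hexadecanoate F6. Dess–Martin oxidation of the secondary alcohol then comes back to the route at 17.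

Step 11. What may go wrong: opening of the peroxy-hemiketal under aqueous base, followed by retro-Claisen cleavage, C4 epimerisation, or decarboxylation of the open β-keto acid on acidification. The fallback sets out from 16. Transesterification with 2-(trimethylsilyl)ethanol (DMAP cat., toluene, reflux) gives 2-(trimethylsilyl)ethyl (4R,8R)-4,8-dimethyl-6-methylidene-3-oxo-16-phenylhexadecanoate F7. Peroxidation as in step 9 gives 2-(trimethylsilyl)ethyl (4R,8R)-4,6,8-trimethyl-3-oxo-16-phenyl-6-[(triethylsilyl)peroxy]hexadecanoate F8. Buffered TBAF as in step 10, with removal of the C6 epimer, gives 2-(trimethylsilyl)ethyl 2-[(3S,4R,6S)-3-hydroxy-4,6-dimethyl-6-[(2R)-2-methyl-10-phenyldecyl]-1,2-dioxan-3-yl]acetate F9. Anhydrous TBAF in THF at 0 °C then removes the silylethyl group without hydroxide and comes back to the route at 20.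

**Further compounds**
F1 | step 5 | (R)-2-methyl-10-phenyldecan-1-ol | C[C@H](CCCCCCCCc1ccccc1)CO
F2 | step 5 | (S)-2-methyl-10-phenyldecyl acetate | C[C@@H](CCCCCCCCc1ccccc1)COC(C)=O
F3 | step 5 | [(9R)-10-iodo-9-methyldecyl]benzene | C[C@H](CCCCCCCCc1ccccc1)CI
F4 | step 5 | (R)-(2-methyl-10-phenyldecyl)zinc iodide | C[C@H](CCCCCCCCc1ccccc1)C[Zn]I
F5 | step 9 | ethyl (4R,8R)-3-hydroxy-4,8-dimethyl-6-methylidene-16-phenylhexadecanoate (both C3 epimers) | C[C@H](CCCCCCCCc1ccccc1)CC(=C)C[C@@H](C)C(O)CC(=O)OCC
F6 | step 9 | ethyl (4R,8R)-3-hydroxy-4,6,8-trimethyl-16-phenyl-6-[(triethylsilyl)peroxy]hexadecanoate (C3 and C6 epimers) | C[C@H](CCCCCCCCc1ccccc1)CC(C)(OO[Si](CC)(CC)CC)C[C@@H](C)C(O)CC(=O)OCC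
F7 | step 11 | 2-(trimethylsilyl)ethyl (4R,8R)-4,8-dimethyl-6-methylidene-3-oxo-16-phenylhexadecanoate | C[C@H](CCCCCCCCc1ccccc1)CC(=C)C[C@@H](C)C(=O)CC(=O)OCC[Si](C)(C)C
F8 | step 11 | 2-(trimethylsilyl)ethyl (4R,8R)-4,6,8-trimethyl-3-oxo-16-phenyl-6-[(triethylsilyl)peroxy]hexadecanoate (both C6 epimers) | C[C@H](CCCCCCCCc1ccccc1)CC(C)(OO[Si](CC)(CC)CC)C[C@@H](C)C(=O)CC(=O)OCC[Si](C)(C)C
F9 | step 11 | 2-(trimethylsilyl)ethyl 2-[(3S,4R,6S)-3-hydroxy-4,6-dimethyl-6-[(2R)-2-methyl-10-phenyldecyl]-1,2-dioxan-3-yl]acetate | C[C@H](CCCCCCCCc1ccccc1)C[C@@]1(C)C[C@@H](C)[C@](O)(CC(=O)OCC[Si](C)(C)C)OO1
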